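## Retrosynthetic overview

1. The target comes from its tris-MOM ether, whose 2,2' biaryl bond is made by Suzuki coupling of a C2-boronate of MOM-protected 8-methoxy-1-naphthol (ring system A) with the 2-bromide of a 4,4'-linked binaphthyl (ring systems B–C).
2. That bromide comes from ortho-bromination and MOM protection of a 4-aryl-8-methoxy-1-naphthol. Its phenolic ring (central naphthalene B) is the only ring built, in the key step: intermolecular Michael addition of an ester-bearing diarylmethyl anion to phenyl vinyl sulfoxide, Dieckmann (Claisen) closure, then sulfoxide elimination and aromatisation.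
3. The diarylmethane comes from a benzylic Suzuki coupling of methyl 2-(bromomethyl)-6-methoxybenzoate with the 4-boronate of ring system C. The boronate is made regioselectively from naphthalene-1,8-diol (mono-MOM ether, acetate-directed para-bromination, acetate exchanged for methyl ether).
4. Order of ring formation: ring systems A and C are taken intact from naphthalene-1,8-diol; the phenolic ring of B is closed onto the methoxybenzoate ring in the key step.

Assumption: the target SMILES carries no stereodescriptors and the molecule has no stereocentre. The 2,2' axis is flanked only by two OH groups and the 4,4' axis only by H atoms, so neither axis is configurationally stable at room temperature and no enantiomer has to be selected.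

## Route

Step 1
Reactants: 1 naphthalene-1,8-diol
Product: 2 8-(methoxymethoxy)naphthalen-1-ol
Conditions: NaH (1.0 equiv), THF, 0 °C; MOMCl (1.0 equiv), 0 °C → rt
Reagents that add atoms: chloromethyl methyl ether (MOMCl), COCCl
Why: Williamson-type O-alkylation of the monophenoxide, which forms selectively because the peri hydrogen bond favours the first deprotonation and leaves the second OH unreactive, so protection stops at the mono-MOM ether.

Step 2
Reactants: 2 8-(methoxymethoxy)naphthalen-1-ol
Product: 3 8-(methoxymethoxy)naphthalen-1-yl acetate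
Conditions: Ac2O, pyridine, DMAP (cat.), CH2Cl2, rt
Reagents that add atoms: acetic anhydride, CC(=O)OC(C)=O
Why: DMAP-catalysed O-acylation turns the second oxygen into an electron-poor acyloxy group, so only the MOM-oxy ring stays activated for the next step.

Step 3
Reactants: 3 8-(methoxymethoxy)naphthalen-1-yl acetate
Product: 4 5-bromo-8-(methoxymethoxy)naphthalen-1-yl acetate
Conditions: NBS (1.05 equiv), MeCN, 0 °C → rt
Reagents that add atoms: N-bromosuccinimide, O=C1CCC(=O)N1Br
Why: Electrophilic aromatic bromination goes para to the alkoxy donor (as 1-alkoxynaphthalenes do with NBS in MeCN) while the acetoxy ring is deactivated, which places bromine para to the oxygen that ends as the free OH of ring system C.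

Step 4
Reactants: 4 5-bromo-8-(methoxymethoxy)naphthalen-1-yl acetate
Product: 6 1-bromo-5-methoxy-4-(methoxymethoxy)naphthalene, via 5-bromo-8-(methoxymethoxy)naphthalen-1-ol 5 (not isolated)
Conditions: K2CO3, MeOH, rt; then MeI, DMF, 45 °C
Reagents that add atoms: iodomethane, CI
Why: Base-mediated transesterification (methanolysis) of the aryl acetate followed by Williamson O-methylation of the liberated phenoxide in the same pot.

Step 5
Reactants: 6 1-bromo-5-methoxy-4-(methoxymethoxy)naphthalene
Product: 7 2-[5-methoxy-4-(methoxymethoxy)naphthalen-1-yl]-4,4,5,5-tetramethyl-1,3,2-dioxaborolane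
Conditions: B2pin2, PdCl2(dppf) (cat.), KOAc, 1,4-dioxane, 90 °C
Reagents that add atoms: bis(pinacolato)diboron, CC1(C)OB(OC1(C)C)B1OC(C)(C)C(C)(C)O1
Why: Miyaura borylation of an unhindered electron-rich aryl bromide is routine, and the MOM and methyl ethers are inert to KOAc and palladium.

Step 6
Reactants: 8 methyl 2-methoxy-6-methylbenzoate
Product: 9 methyl 2-(bromomethyl)-6-methoxybenzoate
Conditions: NBS, AIBN (cat.), PhCF3, 85 °C
Reagents that add atoms: N-bromosuccinimide, O=C1CCC(=O)N1Br
Why: Wohl–Ziegler radical bromination at the only benzylic position; the non-polar radical conditions suppress ring bromination.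

Step 7
Reactants: 7 2-[5-methoxy-4-(methoxymethoxy)naphthalen-1-yl]-4,4,5,5-tetramethyl-1,3,2-dioxaborolane; 9 methyl 2-(bromomethyl)-6-methoxybenzoate
Product: 10 methyl 2-methoxy-6-{[5-methoxy-4-(methoxymethoxy)naphthalen-1-yl]methyl}benzoate
Conditions: Pd(PPh3)4 (cat.), K2CO3, DME/H2O, 80 °C
Reagents that add atoms: none
Why: Suzuki–Miyaura sp2–sp3 coupling; the benzylic bromide adds quickly to zerovalent palladium and has no β-hydrogen, and the 2,6-disubstituted methyl ester resists hydrolysis.

Step 8
Reactants: 10 methyl 2-methoxy-6-{[5-methoxy-4-(methoxymethoxy)naphthalen-1-yl]methyl}benzoate; 11 phenyl vinyl sulfoxide (racemic)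
Product: 13 8-methoxy-4-[5-methoxy-4-(methoxymethoxy)naphthalen-1-yl]-2-(phenylsulfinyl)-3,4-dihydronaphthalen-1(2H)-one, via open-chain Michael adduct 12 (not isolated)
Conditions: LiN(iPr)2 (LDA, 1.1 equiv), THF, −78 °C; then 11 (1.0 equiv, slow addition), −78 → 0 °C; AcOH quench
Reagents that add atoms: none
Why: Intermolecular Michael addition of the ester-stabilised diarylmethyl lithium anion to the vinyl sulfoxide forms the C3–C4 bond of the central naphthalene, and the α-sulfinyl carbanion then closes the ring by Dieckmann (intramolecular Claisen) acylation on the neighbouring ester (Staunton–Weinreb-type annulation), driven by the β-keto sulfoxide enolate; the new stereocentres (C2, C4, sulfur) form as a diastereomer mixture that step 9 erases.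

Step 9
Reactants: 13 8-methoxy-4-[5-methoxy-4-(methoxymethoxy)naphthalen-1-yl]-2-(phenylsulfinyl)-3,4-dihydronaphthalen-1(2H)-one (crude)
Product: 15 8-methoxy-4-[5-methoxy-4-(methoxymethoxy)naphthalen-1-yl]naphthalen-1-ol, via naphthalen-1(4H)-one tautomer 14 (not isolated)
Conditions: toluene, 110 °C
Reagents that add atoms: none
Why: β-Keto sulfoxides undergo thermal syn-elimination of sulfenic acid (sulfoxide pyrolysis) across C2–C3, and the resulting 4H-dienone tautomerises at once to the aromatic naphthol, so no oxidant is needed.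

Step 10
Reactants: 15 8-methoxy-4-[5-methoxy-4-(methoxymethoxy)naphthalen-1-yl]naphthalen-1-ol
Product: 16 2-bromo-8-methoxy-4-[5-methoxy-4-(methoxymethoxy)naphthalen-1-yl]naphthalen-1-ol
Conditions: NBS (1.0 equiv), iPr2NH (cat.), CH2Cl2, 0 °C
Reagents that add atoms: N-bromosuccinimide, O=C1CCC(=O)N1Br
Why: Amine-catalysed ortho-bromination of a phenol (electrophilic aromatic substitution); the para position is blocked by the aryl group and the free naphthol ring is far more reactive than the ether-bearing rings.

Step 11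
Reactants: 16 2-bromo-8-methoxy-4-[5-methoxy-4-(methoxymethoxy)naphthalen-1-yl]naphthalen-1-ol
Product: 17 2-bromo-8-methoxy-1-(methoxymethoxy)-4-[5-methoxy-4-(methoxymethoxy)naphthalen-1-yl]naphthalene
Conditions: NaH, DMF, 0 °C; MOMCl, 0 °C → rt
Reagents that add atoms: chloromethyl methyl ether (MOMCl), COCCl
Why: Williamson-type O-alkylation of the sodium naphthoxide with the small, reactive MOMCl proceeds despite the peri-methoxy and ortho-bromo neighbours, and protects the phenol for the cross-coupling.

Step 12
Reactants: 1 naphthalene-1,8-diol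
Product: 18 8-methoxynaphthalen-1-ol
Conditions: MeI (1.05 equiv), K2CO3, acetone, reflux
Reagents that add atoms: iodomethane, CI
Why: Williamson mono-O-methylation; after the first alkylation the remaining OH is locked in a peri hydrogen bond and is not deprotonated by K2CO3.

Step 13
Reactants: 18 8-methoxynaphthalen-1-ol
Product: 19 1-methoxy-8-(methoxymethoxy)naphthalene
Conditions: NaH, DMF, 0 °C; MOMCl, 0 °C → rt
Reagents that add atoms: chloromethyl methyl ether (MOMCl), COCCl
Why: Williamson-type O-alkylation with the stronger base NaH overcomes the hydrogen-bonded phenol and installs the MOM group that directs the metalation.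

Step 14
Reactants: 19 1-methoxy-8-(methoxymethoxy)naphthalene
Product: 21 2-[8-methoxy-1-(methoxymethoxy)naphthalen-2-yl]-4,4,5,5-tetramethyl-1,3,2-dioxaborolane, via 2-naphthyllithium 20 (not isolated)
Conditions: n-BuLi, TMEDA, Et2O, 0 °C → rt; then iPrOBpin, −78 °C → rt; AcOH quench
Reagents that add atoms: 2-isopropoxy-4,4,5,5-tetramethyl-1,3,2-dioxaborolane (iPrOBpin), CC(C)OB1OC(C)(C)C(C)(C)O1; n-butyllithium, [Li]CCCC (supplies the lithium of intermediate 20 only)
Why: Directed ortho-metalation; the chelating MOM-oxy group is a stronger director than methoxy, so lithiation occurs at C2, and the aryllithium is trapped by the borate ester.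

Step 15
Reactants: 17 2-bromo-8-methoxy-1-(methoxymethoxy)-4-[5-methoxy-4-(methoxymethoxy)naphthalen-1-yl]naphthalene; 21 2-[8-methoxy-1-(methoxymethoxy)naphthalen-2-yl]-4,4,5,5-tetramethyl-1,3,2-dioxaborolane
Product: 22 8-methoxy-2-[8-methoxy-1-(methoxymethoxy)naphthalen-2-yl]-1-(methoxymethoxy)-4-[5-methoxy-4-(methoxymethoxy)naphthalen-1-yl]naphthalene
Conditions: Pd(OAc)2 (cat.), SPhos, K3PO4, toluene/H2O, 90 °C (degassed)
Reagents that add atoms: none
Why: Suzuki–Miyaura coupling with a dialkylbiarylphosphine ligand handles the ortho,ortho'-dioxygenated biaryl; the new axis carries only two ortho substituents and is stereochemically labile, so no stereocontrol is needed.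

Step 16
Reactants: 22 8-methoxy-2-[8-methoxy-1-(methoxymethoxy)naphthalen-2-yl]-1-(methoxymethoxy)-4-[5-methoxy-4-(methoxymethoxy)naphthalen-1-yl]naphthalene
Product: 23 2-(1-hydroxy-8-methoxynaphthalen-2-yl)-4-(4-hydroxy-5-methoxynaphthalen-1-yl)-8-methoxynaphthalen-1-ol (CNP0542019.0)
Conditions: HCl (cat.), MeOH/THF, 50 °C, under N2
Reagents that add atoms: none
Why: Acid-catalysed acetal exchange (MOM cleavage) transfers the three methoxymethyl groups to methanol and leaves the aryl methyl ethers untouched.

## Compound list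

1 | naphthalene-1,8-diol | Oc1cccc2cccc(O)c12 | starting material
2 | 8-(methoxymethoxy)naphthalen-1-ol | COCOc1cccc2cccc(O)c12 | intermediate
3 | 8-(methoxymethoxy)naphthalen-1-yl acetate | COCOc1cccc2cccc(OC(C)=O)c12 | intermediate
4 | 5-bromo-8-(methoxymethoxy)naphthalen-1-yl acetate | COCOc1ccc(Br)c2cccc(OC(C)=O)c12 | intermediate
5 | 5-bromo-8-(methoxymethoxy)naphthalen-1-ol (not isolated) | COCOc1ccc(Br)c2cccc(O)c12 | intermediate
6 | 1-bromo-5-methoxy-4-(methoxymethoxy)naphthalene | COCOc1ccc(Br)c2cccc(OC)c12 | intermediate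
7 | 2-[5-methoxy-4-(methoxymethoxy)naphthalen-1-yl]-4,4,5,5-tetramethyl-1,3,2-dioxaborolane | COCOc1ccc(B3OC(C)(C)C(C)(C)O3)c2cccc(OC)c12 | intermediate
8 | methyl 2-methoxy-6-methylbenzoate | COC(=O)c1c(C)cccc1OC | starting material
9 | methyl 2-(bromomethyl)-6-methoxybenzoate | COC(=O)c1c(CBr)cccc1OC | intermediate
10 | methyl 2-methoxy-6-{[5-methoxy-4-(methoxymethoxy)naphthalen-1-yl]methyl}benzoate | COC(=O)c1c(Cc2ccc(OCOC)c3c(OC)cccc23)cccc1OC | intermediate
11 | phenyl vinyl sulfoxide, racemic | C=CS(=O)c1ccccc1 | starting material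
12 | methyl 2-methoxy-6-{1-[5-methoxy-4-(methoxymethoxy)naphthalen-1-yl]-3-(phenylsulfinyl)propyl}benzoate (present as its lithium α-sulfinyl carbanion, diastereomer mixture, not isolated) | COC(=O)c1c(C(CCS(=O)c2ccccc2)c2ccc(OCOC)c3c(OC)cccc23)cccc1OC | intermediate
13 | 8-methoxy-4-[5-methoxy-4-(methoxymethoxy)naphthalen-1-yl]-2-(phenylsulfinyl)-3,4-dihydronaphthalen-1(2H)-one (racemic diastereomer mixture) | O=C1C(S(=O)c2ccccc2)CC(c2ccc(OCOC)c3c(OC)cccc23)c2cccc(OC)c12 | intermediate
14 | 8-methoxy-4-[5-methoxy-4-(methoxymethoxy)naphthalen-1-yl]naphthalen-1(4H)-one (racemic, not isolated) | O=C1C=CC(c2ccc(OCOC)c3c(OC)cccc23)c2cccc(OC)c12 | intermediate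
15 | 8-methoxy-4-[5-methoxy-4-(methoxymethoxy)naphthalen-1-yl]naphthalen-1-ol | Oc1ccc(-c2ccc(OCOC)c3c(OC)cccc23)c2cccc(OC)c12 | intermediate
16 | 2-bromo-8-methoxy-4-[5-methoxy-4-(methoxymethoxy)naphthalen-1-yl]naphthalen-1-ol | Oc1c(Br)cc(-c2ccc(OCOC)c3c(OC)cccc23)c2cccc(OC)c12 | intermediate
17 | 2-bromo-8-methoxy-1-(methoxymethoxy)-4-[5-methoxy-4-(methoxymethoxy)naphthalen-1-yl]naphthalene | COCOc1c(Br)cc(-c2ccc(OCOC)c3c(OC)cccc23)c2cccc(OC)c12 | intermediate
18 | 8-methoxynaphthalen-1-ol | COc1cccc2cccc(O)c12 | intermediate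
19 | 1-methoxy-8-(methoxymethoxy)naphthalene | COCOc1cccc2cccc(OC)c12 | intermediate
20 | [8-methoxy-1-(methoxymethoxy)naphthalen-2-yl]lithium (not isolated) | [Li]c1ccc2cccc(OC)c2c1OCOC | intermediate
21 | 2-[8-methoxy-1-(methoxymethoxy)naphthalen-2-yl]-4,4,5,5-tetramethyl-1,3,2-dioxaborolane | COCOc1c(B3OC(C)(C)C(C)(C)O3)ccc2cccc(OC)c12 | intermediate
22 | 8-methoxy-2-[8-methoxy-1-(methoxymethoxy)naphthalen-2-yl]-1-(methoxymethoxy)-4-[5-methoxy-4-(methoxymethoxy)naphthalen-1-yl]naphthalene | COCOc1c(-c2cc(-c3ccc(OCOC)c4c(OC)cccc34)c3cccc(OC)c3c2OCOC)ccc2cccc(OC)c12 | intermediate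
23 | 2-(1-hydroxy-8-methoxynaphthalen-2-yl)-4-(4-hydroxy-5-methoxynaphthalen-1-yl)-8-methoxynaphthalen-1-ol | COc1cccc2ccc(-c3cc(-c4ccc(O)c5c(OC)cccc45)c4cccc(OC)c4c3O)c(O)c12 | target

## Step count and risk

Total steps: 16. Longest linear sequence: 12 steps (1 → 2 → 3 → 4 → 6 → 7 → 10 → 13 → 15 → 16 → 17 → 22 → 23, that is steps 1–5, 7–11, 15 and 16).

The three steps most likely to fail:

Step 8. The hindered diarylmethyl anion may add sluggishly to the vinyl sulfoxide, or the adduct carbanion may oligomerise 11 before the ring closes. The fallback sets out from 10 and comes back at 15. The same lithium anion of 10 is added to methyl acrylate instead, and Michael addition with Dieckmann closure gives the enolisable β-keto ester methyl 8-methoxy-4-[5-methoxy-4-(methoxymethoxy)naphthalen-1-yl]-1-oxo-1,2,3,4-tetrahydronaphthalene-2-carboxylate F1. Krapcho dealkoxycarbonylation (LiCl, wet DMSO, 140 °C) gives the tetralone 8-methoxy-4-[5-methoxy-4-(methoxymethoxy)naphthalen-1-yl]-3,4-dihydronaphthalen-1(2H)-one F2. LiN(iPr)2 and Me3SiCl convert it into the silyl enol ether {[8-methoxy-4-(5-methoxy-4-(methoxymethoxy)naphthalen-1-yl)-3,4-dihydronaphthalen-1-yl]oxy}trimethylsilane F3. Saegusa–Ito dehydrogenation with Pd(OAc)2 in MeCN then leads through dienone 14 to naphthol 15.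

Step 14. Lithiation could occur partly at C7 (next to the methoxy group) or be incomplete. The fallback sets out from 18 and comes back at 21. Amine-catalysed ortho-bromination of 18 (NBS, cat. iPr2NH, CH2Cl2, 0 °C) gives 2-bromo-8-methoxynaphthalen-1-ol F4, which is separable from any para isomer at this early stage. NaH and MOMCl give 2-bromo-8-methoxy-1-(methoxymethoxy)naphthalene F5, and Miyaura borylation (B2pin2, PdCl2(dppf), KOAc, dioxane, 90 °C) gives 21 with the boron position fixed by the bromide.

Step 15. The ortho-alkoxy boronate 21 may protodeboronate faster than it couples with the hindered bromide. The fallback sets out from 19 and 17 and comes back at 22. Compound 19 is lithiated as in step 14 to 20 and transmetalated with ZnCl2 to chlorido[8-methoxy-1-(methoxymethoxy)naphthalen-2-yl]zinc F6. Negishi coupling of this organozinc with 17 (Pd(OAc)2, SPhos, THF, 60 °C) gives 22 without aqueous base. If the lithiation of step 14 is also the problem, the same organozinc is reached from the bromide of the step 14 fallback by bromine–lithium exchange.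

## Further compounds

F1 | step 8 | methyl 8-methoxy-4-[5-methoxy-4-(methoxymethoxy)naphthalen-1-yl]-1-oxo-1,2,3,4-tetrahydronaphthalene-2-carboxylate | COC(=O)C1CC(c2ccc(OCOC)c3c(OC)cccc23)c2cccc(OC)c2C1=O
F2 | step 8 | 8-methoxy-4-[5-methoxy-4-(methoxymethoxy)naphthalen-1-yl]-3,4-dihydronaphthalen-1(2H)-one | O=C1CCC(c2ccc(OCOC)c3c(OC)cccc23)c2cccc(OC)c12
F3 | step 8 | {[8-methoxy-4-(5-methoxy-4-(methoxymethoxy)naphthalen-1-yl)-3,4-dihydronaphthalen-1-yl]oxy}trimethylsilane | C[Si](C)(C)OC1=CCC(c2ccc(OCOC)c3c(OC)cccc23)c2cccc(OC)c12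
F4 | step 14 | 2-bromo-8-methoxynaphthalen-1-ol | COc1cccc2ccc(Br)c(O)c12
F5 | step 14 | 2-bromo-8-methoxy-1-(methoxymethoxy)naphthalene | COCOc1c(Br)ccc2cccc(OC)c12
F6 | step 15 | chlorido[8-methoxy-1-(methoxymethoxy)naphthalen-2-yl]zinc | Cl[Zn]c1ccc2cccc(OC)c2c1OCOC
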